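Ring B, the hexasubstituted isobutyryl-bearing benzene, is disconnected so that its adjacent C–CH3 and C–OCH3 carbons are the two sp carbons of 1-methoxypropyne and its other four ring carbons come from a 3-silyloxy-4-(benzyloxymethyl)cyclobutenone. One thermal cascade then closes the ring with both new C–C bonds and delivers the three oxygens differentiated (OH, OMe, OSi), the bridge carbon as CH2OBn and one free C–H for acylation. Because ring C carries the same pattern with acetyl, the same aryl bromide serves both outer rings; each benzylic ether is finally ionised to an ortho-quinone methide and captured by the (R)-2-methylbutanoylphloroglucinol ring A.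

Key step: step 4

Remark: the stereocentre written in the target is (R); (R)-2-methylbutanoic acid and the two N-methoxy-N-methylamides are taken to be commercial.

Step 1
Reactants: 1 chloroacetaldehyde dimethyl acetal
Product: 3 1-methoxyprop-1-yne, via sodium methoxyacetylide 2 (not isolated)
Conditions: NaNH2 (3 equiv), liq. NH3, −33 °C; then MeI, −33 °C to rt
Reagents that add atoms: iodomethane, CI
Why: Excess amide effects two eliminations from the β-chloro acetal (loss of methanol, then of HCl) to give the acetylide, which is C-methylated by SN2 alkylation in liquid ammonia, the standard route to 1-alkoxyalk-1-ynes.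

Step 2
Reactants: 4 ethyl bromoacetate; 5 triisopropylsilyl chloride
Product: 8 (ethynyloxy)triisopropylsilane, via lithium enolate of ethyl bromoacetate 6 (not isolated), via lithium ethynolate 7 (not isolated)
Conditions: LiN(SiMe3)2, THF, −78 °C; t-BuLi (2 equiv), −78 to 0 °C; then 5, −78 °C to rt
Reagents that add atoms: none
Why: Deprotonation gives the bromo enolate, bromine–lithium exchange then triggers loss of lithium ethoxide (ynolate formation by cleavage of an ester dianion), and the bulky chlorosilane should silylate the ynolate on oxygen, not on carbon.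

Step 3
Reactants: 9 3-(benzyloxy)propanoic acid; 8 (ethynyloxy)triisopropylsilane
Product: 12 4-[(benzyloxy)methyl]-3-(triisopropylsilyloxy)cyclobut-2-en-1-one (racemic), via 3-(benzyloxy)propanoyl chloride 10 (not isolated), via (benzyloxymethyl)ketene 11 (not isolated)
Conditions: (COCl)2, cat. DMF, CH2Cl2, 0 °C to rt, concentrate; then 8, Et3N (slow addition), CH2Cl2, 0 °C to rt
Reagents that add atoms: none
Why: Dehydrochlorination of the acid chloride gives the ketene, whose carbonyl carbon bonds to the nucleophilic terminal carbon of the silyl ynol ether in a regioselective [2+2] ketene–alkyne cycloaddition, the new sp3 centre at C4 being formed racemic and erased in step 4.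

Step 4
Reactants: 12 4-[(benzyloxy)methyl]-3-(triisopropylsilyloxy)cyclobut-2-en-1-one; 3 1-methoxyprop-1-yne
Product: 17 2-[(benzyloxy)methyl]-5-methoxy-6-methyl-3-(triisopropylsilyloxy)phenol, via vinylketene 13 (not isolated), via 4-vinylcyclobutenone adduct 14 (not isolated), via dienylketene 15 (not isolated), via cyclohexa-2,4-dienone 16 (not isolated)
Conditions: 3 (3 equiv), PhMe, sealed tube, 80 °C then 120 °C
Reagents that add atoms: none
Why: Thermal 4π-electrocyclic opening of the C1–C4 bond of 12 gives vinylketene 13, whose ketene C=C adds [2+2] to 3 to give 14; a second 4π opening gives dienylketene 15, which closes by thermal disrotatory 6π-electrocyclization to dienone 16 and tautomerises to phenol 17 (Danheiser benzannulation of a cyclobutenone with an ynol ether). The six-membered ring is thus closed pericyclically, its two new skeletal bonds being C(OH)–C(CH3) and C(OCH3)–C(H). No stereocentre survives, since the sp3 centres of 12, 14 and 16 are lost on aromatisation. The step needs regiocontrol, which the polarised ynol ether supplies: its nucleophilic methyl-bearing carbon attacks the electrophilic ketene carbon, so CH3 ends ortho to the new OH and OCH3 next to CH3. Outward rotation of the CH2OBn group in the first opening places it on the outside of the triene terminus, which favours the 6π closure. Excess 3 should outcompete capture of the ketenes by the phenol as it forms.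

Step 5
Reactants: 17 2-[(benzyloxy)methyl]-5-methoxy-6-methyl-3-(triisopropylsilyloxy)phenol
Product: 18 2-[(benzyloxy)methyl]-4-bromo-5-methoxy-6-methyl-3-(triisopropylsilyloxy)phenol
Conditions: NBS (1.0 equiv), CH2Cl2, −40 to 0 °C
Reagents that add atoms: N-bromosuccinimide, O=C1CCC(=O)N1Br
Why: Electrophilic aromatic bromination can only take place at the single unsubstituted ring carbon, which is para to the free hydroxyl and flanked by two oxygen donors.

Step 6
Reactants: 18 2-[(benzyloxy)methyl]-4-bromo-5-methoxy-6-methyl-3-(triisopropylsilyloxy)phenol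
Product: 19 1-bromo-3-[(benzyloxy)methyl]-4-(tert-butyldimethylsilyloxy)-6-methoxy-5-methyl-2-(triisopropylsilyloxy)benzene
Conditions: TBSCl, imidazole, DMF, rt
Reagents that add atoms: tert-butyldimethylsilyl chloride, CC(C)(C)[Si](C)(C)Cl
Why: Imidazole-promoted O-silylation masks the acidic phenol before metalation and avoids any Lewis acid that could ionise the electron-rich benzylic ether.

Step 7
Reactants: 19 1-bromo-3-[(benzyloxy)methyl]-4-(tert-butyldimethylsilyloxy)-6-methoxy-5-methyl-2-(triisopropylsilyloxy)benzene; 20 N-methoxy-N-methylisobutyramide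
Product: 23 1-[3-[(benzyloxy)methyl]-4-(tert-butyldimethylsilyloxy)-6-methoxy-5-methyl-2-(triisopropylsilyloxy)phenyl]-2-methylpropan-1-one, via aryllithium 21 (not isolated), via lithium hemiaminal adduct 22 (not isolated)
Conditions: t-BuLi (2.1 equiv), Et2O, −78 °C; then 20, −78 to 0 °C; aq. NH4Cl
Reagents that add atoms: none
Why: Bromine–lithium exchange at −78 °C is faster than benzylic deprotonation or migration of the sluggish neighbouring triisopropylsilyl group, and the strongly nucleophilic aryllithium adds only once to the α-branched amide because the chelated adduct 22 collapses to the ketone only on work-up (Weinreb ketone synthesis).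

Step 8
Reactants: 23 1-[3-[(benzyloxy)methyl]-4-(tert-butyldimethylsilyloxy)-6-methoxy-5-methyl-2-(triisopropylsilyloxy)phenyl]-2-methylpropan-1-one
Product: 24 1-[3-[(benzyloxy)methyl]-2,4-dihydroxy-6-methoxy-5-methylphenyl]-2-methylpropan-1-one
Conditions: Bu4NF (2.2 equiv), AcOH (2.2 equiv), THF, 0 °C
Reagents that add atoms: none
Why: Fluoride cleaves both aryl silyl ethers (desilylation), while the acetic acid buffer keeps the liberated phenoxide from expelling benzyloxide.

Step 9
Reactants: 19 1-bromo-3-[(benzyloxy)methyl]-4-(tert-butyldimethylsilyloxy)-6-methoxy-5-methyl-2-(triisopropylsilyloxy)benzene; 25 N-methoxy-N-methylacetamide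
Product: 28 1-[3-[(benzyloxy)methyl]-4-(tert-butyldimethylsilyloxy)-6-methoxy-5-methyl-2-(triisopropylsilyloxy)phenyl]ethan-1-one, via arylmagnesium bromide 26 (not isolated), via magnesium hemiaminal adduct 27 (not isolated)
Conditions: Mg turnings, LiCl, cat. I2, THF, rt; then 25, 0 °C to rt; aq. NH4Cl
Reagents that add atoms: none
Why: LiCl-assisted insertion of magnesium into the C–Br bond of the trioxygenated aryl bromide gives a Grignard reagent that is less basic than the aryllithium, so it should add to the enolisable acetamide instead of deprotonating it and should not trigger silyl migration, the chelated adduct 27 releasing the methyl ketone only on work-up (Grignard formation and Weinreb ketone synthesis).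

Step 10
Reactants: 28 1-[3-[(benzyloxy)methyl]-4-(tert-butyldimethylsilyloxy)-6-methoxy-5-methyl-2-(triisopropylsilyloxy)phenyl]ethan-1-one
Product: 29 1-[3-[(benzyloxy)methyl]-2,4-dihydroxy-6-methoxy-5-methylphenyl]ethan-1-one
Conditions: Bu4NF (2.2 equiv), AcOH (2.2 equiv), THF, 0 °C
Reagents that add atoms: none
Why: Buffered fluoride desilylation frees both phenols as in step 8.

Step 11
Reactants: 30 (R)-2-methylbutanoic acid; 31 phloroglucinol
Product: 33 (2R)-2-methyl-1-(2,4,6-trihydroxyphenyl)butan-1-one, via (R)-2-methylbutanoyl chloride 32 (not isolated)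
Conditions: (COCl)2, cat. DMF, CH2Cl2, 0 °C to rt; then 31, AlCl3 (3 equiv), CH2Cl2/PhNO2, 0 °C to rt; aq. HCl
Reagents that add atoms: none
Why: Friedel–Crafts C-acylation of phloroglucinol stops after one acyl group because the chelated ketone deactivates the ring, and the stereocentre comes unchanged from the chiral-pool acid, the low temperature limiting enolisation of the acyl species.

Step 12
Reactants: 29 1-[3-[(benzyloxy)methyl]-2,4-dihydroxy-6-methoxy-5-methylphenyl]ethan-1-one; 33 (2R)-2-methyl-1-(2,4,6-trihydroxyphenyl)butan-1-one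
Product: 35 (2R)-1-[3-[(3-acetyl-2,6-dihydroxy-4-methoxy-5-methylphenyl)methyl]-2,4,6-trihydroxyphenyl]-2-methylbutan-1-one, via acetyl ortho-quinone methide 34 (not isolated)
Conditions: 33 (3 equiv), TsOH·H2O (10 mol %), (CF3)2CHOH/CH2Cl2, 0 °C to rt
Reagents that add atoms: none
Why: Acid in the ionising solvent converts the ortho-hydroxybenzyl ether into ortho-quinone methide 34, which is captured through carbon by a free ring position of 33 (Friedel–Crafts-type benzylation), excess 33 suppressing double alkylation and no stereocentre being formed.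

Step 13
Reactants: 35 (2R)-1-[3-[(3-acetyl-2,6-dihydroxy-4-methoxy-5-methylphenyl)methyl]-2,4,6-trihydroxyphenyl]-2-methylbutan-1-one; 24 1-[3-[(benzyloxy)methyl]-2,4-dihydroxy-6-methoxy-5-methylphenyl]-2-methylpropan-1-one
Product: 37 (2R)-1-[3-[(3-acetyl-2,6-dihydroxy-4-methoxy-5-methylphenyl)methyl]-5-[[2,6-dihydroxy-4-methoxy-3-methyl-5-(2-methylpropanoyl)phenyl]methyl]-2,4,6-trihydroxyphenyl]-2-methylbutan-1-one, via isobutyryl ortho-quinone methide 36 (not isolated)
Conditions: 24 (1.1 equiv), TsOH·H2O (10 mol %), (CF3)2CHOH/CH2Cl2, 0 °C to rt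
Reagents that add atoms: none
Why: The same ionisation of 24 gives 36, to which the only unsubstituted aromatic carbon of 35 (on ring A) adds in a Friedel–Crafts-type benzylation, the (R) centre not being enolised under mild acid at low temperature.

Compound list
1 | chloroacetaldehyde dimethyl acetal (2-chloro-1,1-dimethoxyethane) | COC(CCl)OC | starting material
2 | sodium methoxyacetylide | [Na]C#COC | intermediate
3 | 1-methoxyprop-1-yne | CC#COC | intermediate
4 | ethyl bromoacetate | CCOC(=O)CBr | starting material
5 | triisopropylsilyl chloride | CC(C)[Si](Cl)(C(C)C)C(C)C | starting material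
6 | lithium enolate of ethyl bromoacetate | CCOC(O[Li])=CBr | intermediate
7 | lithium ethynolate | [Li]OC#C | intermediate
8 | (ethynyloxy)triisopropylsilane (triisopropylsilyloxyacetylene) | C#CO[Si](C(C)C)(C(C)C)C(C)C | intermediate
9 | 3-(benzyloxy)propanoic acid | OC(=O)CCOCc1ccccc1 | starting material
10 | 3-(benzyloxy)propanoyl chloride | ClC(=O)CCOCc1ccccc1 | intermediate
11 | (benzyloxymethyl)ketene, 3-(benzyloxy)prop-1-en-1-one | O=C=CCOCc1ccccc1 | intermediate
12 | 4-[(benzyloxy)methyl]-3-(triisopropylsilyloxy)cyclobut-2-en-1-one, racemic | CC(C)[Si](OC1=CC(=O)C1COCc1ccccc1)(C(C)C)C(C)C | intermediate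
13 | vinylketene, (3Z)-5-(benzyloxy)-3-(triisopropylsilyloxy)penta-1,3-dien-1-one | O=C=C/C(O[Si](C(C)C)(C(C)C)C(C)C)=C/COCc1ccccc1 | intermediate
14 | 4-[(1Z)-3-(benzyloxy)-1-(triisopropylsilyloxy)prop-1-en-1-yl]-3-methoxy-2-methylcyclobut-2-en-1-one, racemic | CC1=C(OC)C(C1=O)/C(O[Si](C(C)C)(C(C)C)C(C)C)=C/COCc1ccccc1 | intermediate
15 | dienylketene, (3E,5Z)-7-(benzyloxy)-3-methoxy-2-methyl-5-(triisopropylsilyloxy)hepta-1,3,5-trien-1-one | O=C=C(C)/C(OC)=C\C(O[Si](C(C)C)(C(C)C)C(C)C)=C\COCc1ccccc1 | intermediate
16 | 6-[(benzyloxy)methyl]-3-methoxy-2-methyl-5-(triisopropylsilyloxy)cyclohexa-2,4-dien-1-one, racemic | CC1=C(OC)C=C(O[Si](C(C)C)(C(C)C)C(C)C)C(COCc2ccccc2)C1=O | intermediate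
17 | 2-[(benzyloxy)methyl]-5-methoxy-6-methyl-3-(triisopropylsilyloxy)phenol | Cc1c(O)c(COCc2ccccc2)c(O[Si](C(C)C)(C(C)C)C(C)C)cc1OC | intermediate
18 | 2-[(benzyloxy)methyl]-4-bromo-5-methoxy-6-methyl-3-(triisopropylsilyloxy)phenol | Cc1c(O)c(COCc2ccccc2)c(O[Si](C(C)C)(C(C)C)C(C)C)c(Br)c1OC | intermediate
19 | 1-bromo-3-[(benzyloxy)methyl]-4-(tert-butyldimethylsilyloxy)-6-methoxy-5-methyl-2-(triisopropylsilyloxy)benzene | Cc1c(O[Si](C)(C)C(C)(C)C)c(COCc2ccccc2)c(O[Si](C(C)C)(C(C)C)C(C)C)c(Br)c1OC | intermediate
20 | N-methoxy-N-methylisobutyramide | CC(C)C(=O)N(C)OC | starting material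
21 | aryllithium from 19 (lithium in place of bromine) | [Li]c1c(O[Si](C(C)C)(C(C)C)C(C)C)c(COCc2ccccc2)c(O[Si](C)(C)C(C)(C)C)c(C)c1OC | intermediate
22 | lithium hemiaminal adduct of 21 and 20 | CC(C)C(O[Li])(N(C)OC)c1c(O[Si](C(C)C)(C(C)C)C(C)C)c(COCc2ccccc2)c(O[Si](C)(C)C(C)(C)C)c(C)c1OC | intermediate
23 | 1-[3-[(benzyloxy)methyl]-4-(tert-butyldimethylsilyloxy)-6-methoxy-5-methyl-2-(triisopropylsilyloxy)phenyl]-2-methylpropan-1-one | CC(C)C(=O)c1c(O[Si](C(C)C)(C(C)C)C(C)C)c(COCc2ccccc2)c(O[Si](C)(C)C(C)(C)C)c(C)c1OC | intermediate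
24 | 1-[3-[(benzyloxy)methyl]-2,4-dihydroxy-6-methoxy-5-methylphenyl]-2-methylpropan-1-one (ring B electrophile) | CC(C)C(=O)c1c(O)c(COCc2ccccc2)c(O)c(C)c1OC | intermediate
25 | N-methoxy-N-methylacetamide | CC(=O)N(C)OC | starting material
26 | arylmagnesium bromide from 19 (MgBr in place of bromine) | Br[Mg]c1c(O[Si](C(C)C)(C(C)C)C(C)C)c(COCc2ccccc2)c(O[Si](C)(C)C(C)(C)C)c(C)c1OC | intermediate
27 | bromomagnesium hemiaminal adduct of 26 and 25 | CC(O[Mg]Br)(N(C)OC)c1c(O[Si](C(C)C)(C(C)C)C(C)C)c(COCc2ccccc2)c(O[Si](C)(C)C(C)(C)C)c(C)c1OC | intermediate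
28 | 1-[3-[(benzyloxy)methyl]-4-(tert-butyldimethylsilyloxy)-6-methoxy-5-methyl-2-(triisopropylsilyloxy)phenyl]ethan-1-one | CC(=O)c1c(O[Si](C(C)C)(C(C)C)C(C)C)c(COCc2ccccc2)c(O[Si](C)(C)C(C)(C)C)c(C)c1OC | intermediate
29 | 1-[3-[(benzyloxy)methyl]-2,4-dihydroxy-6-methoxy-5-methylphenyl]ethan-1-one (ring C electrophile) | CC(=O)c1c(O)c(COCc2ccccc2)c(O)c(C)c1OC | intermediate
30 | (R)-2-methylbutanoic acid | CC[C@@H](C)C(=O)O | starting material
31 | phloroglucinol (benzene-1,3,5-triol) | Oc1cc(O)cc(O)c1 | starting material
32 | (R)-2-methylbutanoyl chloride | CC[C@@H](C)C(Cl)=O | intermediate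
33 | (2R)-2-methyl-1-(2,4,6-trihydroxyphenyl)butan-1-one (ring A) | CC[C@@H](C)C(=O)c1c(O)cc(O)cc1O | intermediate
34 | ortho-quinone methide of ring C, 4-acetyl-3-hydroxy-5-methoxy-6-methyl-2-methylidenecyclohexa-3,5-dien-1-one | C=C1C(=O)C(C)=C(OC)C(C(C)=O)=C1O | intermediate
35 | (2R)-1-[3-[(3-acetyl-2,6-dihydroxy-4-methoxy-5-methylphenyl)methyl]-2,4,6-trihydroxyphenyl]-2-methylbutan-1-one (ring A–ring C dimer) | CC[C@@H](C)C(=O)c1c(O)c(Cc2c(O)c(C)c(OC)c(C(C)=O)c2O)c(O)cc1O | intermediate
36 | ortho-quinone methide of ring B, 3-hydroxy-5-methoxy-6-methyl-2-methylidene-4-(2-methylpropanoyl)cyclohexa-3,5-dien-1-one | C=C1C(=O)C(C)=C(OC)C(C(=O)C(C)C)=C1O | intermediate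
37 | (2R)-1-[3-[(3-acetyl-2,6-dihydroxy-4-methoxy-5-methylphenyl)methyl]-5-[[2,6-dihydroxy-4-methoxy-3-methyl-5-(2-methylpropanoyl)phenyl]methyl]-2,4,6-trihydroxyphenyl]-2-methylbutan-1-one | CC[C@@H](C)C(=O)c1c(O)c(Cc2c(O)c(C)c(OC)c(C(C)=O)c2O)c(O)c(Cc2c(O)c(C)c(OC)c(C(=O)C(C)C)c2O)c1O | target

Total step count: 13 steps.
Longest linear sequence: 9 steps (steps 2, 3, 4, 5, 6, 9, 10, 12, 13).

Steps most likely to fail

Step 2. The process at risk is silylation of the unsubstituted ynolate at carbon instead of oxygen, or further metalation of its C–H, either of which would lead to a silylketene. The fallback sets out from 5. Lithium (trimethylsilyl)acetylide, made from commercial (trimethylsilyl)acetylene and n-BuLi in THF at −78 °C, is oxidised with LiOOt-Bu (from t-BuOOH and LiN(SiMe3)2) to the C-silylated ynolate. Its blocked carbon terminus should direct 5 to oxygen and give triisopropyl{[(trimethylsilyl)ethynyl]oxy}silane F1. K2CO3 in MeOH at 0 °C should then remove the alkynyl trimethylsilyl group, and the fallback comes back to the route at 8.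

Step 4. The process at risk is loss of the silyloxy-substituted cyclobutenone or its vinylketene (silyl transfer, oligomerisation, capture by the phenol formed) before the cycloaddition, or stalling at the stage of 14. The fallback exchanges the roles of the two partners and sets out from 1. NaNH2 in liquid NH3 followed by an NH4Cl quench should give methoxyacetylene F2. Methylketene, generated from propanoyl chloride and Et3N, should add [2+2] to F2 and give 3-methoxy-4-methylcyclobut-2-en-1-one F3, a 3-alkoxy-4-alkylcyclobutenone of a well-used class. Commercial benzyl propargyl ether is lithiated with n-BuLi, oxidised with LiOOt-Bu and silylated with 5 to give {[3-(benzyloxy)prop-1-yn-1-yl]oxy}triisopropylsilane F4. Heating F3 with F4 in toluene runs the same cascade, the vinylketene carbonyl carbon now bonding to the CH2OBn-bearing alkyne carbon, and should come back to the route at 17. This path needs neither 8 nor the β-alkoxy ketene 11.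

Step 13. The process at risk is acid-promoted reversal of the methylene bridge already present in 35, which would exchange outer rings and give symmetrical trimers while the less reactive benzylic ether of 24 is being ionised. The fallback separates ionisation from coupling and sets out from 24. Solvolysis in AcOH with catalytic TsOH·H2O at 40 °C should exchange benzyloxy for acetoxy and give [2,6-dihydroxy-4-methoxy-3-methyl-5-(2-methylpropanoyl)phenyl]methyl acetate F5. F5 and 35 are then combined with i-Pr2NEt in MeCN at room temperature, where the phenoxide of F5 expels acetate to give 36 without acid and the phenoxide of 35 adds through carbon, so that the fallback comes back to the route at 37.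

Further compounds
F1 | step 2 | triisopropyl{[(trimethylsilyl)ethynyl]oxy}silane | C[Si](C)(C)C#CO[Si](C(C)C)(C(C)C)C(C)C
F2 | step 4 | methoxyacetylene | COC#C
F3 | step 4 | 3-methoxy-4-methylcyclobut-2-en-1-one, racemic | COC1=CC(=O)C1C
F4 | step 4 | {[3-(benzyloxy)prop-1-yn-1-yl]oxy}triisopropylsilane | CC(C)[Si](OC#CCOCc1ccccc1)(C(C)C)C(C)C
F5 | step 13 | [2,6-dihydroxy-4-methoxy-3-methyl-5-(2-methylpropanoyl)phenyl]methyl acetate | CC(C)C(=O)c1c(O)c(COC(C)=O)c(O)c(C)c1OC
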